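The route rests on disconnecting the aryl ether bond O1–C7a of the dihydrobenzofuran. Ring B carries a formyl group at C5, para to C7a, so a fluoride at C7a is activated for intramolecular nucleophilic aromatic substitution by the C2 alkoxide. One operation closes the five-membered ring, keeps both stereocentres (open-chain syn becomes ring trans) and leaves the aldehyde as the anchor for the C5 propyl chain. The precursor is an acyclic (1R,2S) 1,3-diol derivative from an Evans syn-aldol reaction: free benzylic C2 hydroxyl, TBDPS ether on the primary oxygen (O9), O-benzyl ring A, and a 2-fluoro-3-methoxy-5-formylphenyl group on C3.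

Key step: step 10

Remark: benzofuran numbering is used for the target and its open-chain precursors (O1, C2, C3, C3a, C4–C7, C7a; C9 is the CH2O carbon on C3; ring A is the guaiacyl ring on C2, ring B the benzo ring); the (2R,3S) trans configuration read from the SMILES corresponds to a (1R,2S) syn open-chain array and calls for the (R)-configured oxazolidinone; BrZnCH2CO2Et is taken as a preformed THF solution.

Step 1
Reactants: 1 4-fluoro-3-methoxybenzaldehyde
Product: 2 2-(4-fluoro-3-methoxyphenyl)-1,3-dioxolane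
Conditions: HOCH2CH2OH, p-TsOH·H2O (cat.), toluene, reflux, Dean–Stark
Reagents that add atoms: ethylene glycol, OCCO
Why: Acid-catalysed acetalisation with azeotropic removal of water masks the formyl group as a cyclic acetal that should tolerate the organolithium, zinc enolate, boron enolate and hydride steps that follow.

Step 2
Reactants: 2 2-(4-fluoro-3-methoxyphenyl)-1,3-dioxolane
Product: 4 2-(4-fluoro-3-iodo-5-methoxyphenyl)-1,3-dioxolane, via aryllithium 3 (not isolated)
Conditions: s-BuLi, PMDTA, THF, −78 °C; then I2, −78 °C → rt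
Reagents that add atoms: iodine, II
Why: Directed ortho-metalation under acidity control, in which s-BuLi saturated by PMDTA cannot chelate the methoxy or acetal oxygens and should remove the most acidic and least hindered ring proton, the one next to fluorine (the proton between OMe and the acetal is flanked on both sides), followed by iodination of the aryllithium at −78 °C before loss of LiF to an aryne can set in.

Step 3
Reactants: 4 2-(4-fluoro-3-iodo-5-methoxyphenyl)-1,3-dioxolane
Product: 5 ethyl 2-[5-(1,3-dioxolan-2-yl)-2-fluoro-3-methoxyphenyl]acetate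
Conditions: BrZnCH2CO2Et, Pd2(dba)3 (cat.), XPhos (cat.), THF, 60 °C
Reagents that add atoms: (2-ethoxy-2-oxoethyl)zinc bromide, CCOC(=O)C[Zn]Br
Why: Negishi-type coupling of a Reformatsky reagent (palladium-catalysed α-arylation of a zinc ester enolate), in which oxidative addition should occur only at the carbon–iodine bond and the neutral zinc enolate leaves the acetal and the aryl fluoride untouched.

Step 4
Reactants: 5 ethyl 2-[5-(1,3-dioxolan-2-yl)-2-fluoro-3-methoxyphenyl]acetate
Product: 6 2-[5-(1,3-dioxolan-2-yl)-2-fluoro-3-methoxyphenyl]acetic acid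
Conditions: LiOH·H2O, THF/H2O (3:1), rt; then 1 M HCl to pH 5, 0 °C
Reagents that add atoms: lithium hydroxide, [Li+].[OH-]
Why: Saponification of an unhindered ethyl ester; the acetal is stable to base and should survive the brief, cold acidification to pH 5.

Step 5
Reactants: 6 2-[5-(1,3-dioxolan-2-yl)-2-fluoro-3-methoxyphenyl]acetic acid; 7 (R)-4-benzyl-2-oxazolidinone
Product: 9 (R)-4-benzyl-3-{2-[5-(1,3-dioxolan-2-yl)-2-fluoro-3-methoxyphenyl]acetyl}-1,3-oxazolidin-2-one, via mixed pivalic anhydride 8 (not isolated)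
Conditions: t-BuCOCl, Et3N, THF, −20 °C; then 7, LiCl, −20 °C → rt
Reagents that add atoms: none
Why: N-Acylation of the oxazolidinone through a mixed pivalic anhydride under LiCl/Et3N activation, in which the nucleophile should attack the less hindered arylacetyl carbonyl; the stereocentre of the auxiliary is not involved.

Step 6
Reactants: 9 (R)-4-benzyl-3-{2-[5-(1,3-dioxolan-2-yl)-2-fluoro-3-methoxyphenyl]acetyl}-1,3-oxazolidin-2-one; 10 O-benzylvanillin (4-benzyloxy-3-methoxybenzaldehyde)
Product: 13 (R)-4-benzyl-3-{(2R,3R)-3-[4-(benzyloxy)-3-methoxyphenyl]-2-[5-(1,3-dioxolan-2-yl)-2-fluoro-3-methoxyphenyl]-3-hydroxypropanoyl}-1,3-oxazolidin-2-one, via Z-boron enolate 11 (not isolated), via boron aldolate 12 (not isolated)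
Conditions: Bu2BOTf, i-Pr2NEt, CH2Cl2, −78 → 0 °C; then 10, −78 → 0 °C; then pH 7 buffer, MeOH, 30% H2O2, 0 °C
Reagents that add atoms: none
Why: Evans syn-aldol reaction, in which the Z dibutylboron enolate reacts through a chair Zimmerman–Traxler transition state with the imide dipoles opposed and the aldehyde approaching the enolate face away from the benzyl group of the (R)-auxiliary, so that both new stereocentres (2R,3R, syn) are set by the auxiliary.

Step 7
Reactants: 13 (R)-4-benzyl-3-{(2R,3R)-3-[4-(benzyloxy)-3-methoxyphenyl]-2-[5-(1,3-dioxolan-2-yl)-2-fluoro-3-methoxyphenyl]-3-hydroxypropanoyl}-1,3-oxazolidin-2-one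
Product: 14 (1R,2S)-1-[4-(benzyloxy)-3-methoxyphenyl]-2-[5-(1,3-dioxolan-2-yl)-2-fluoro-3-methoxyphenyl]propane-1,3-diol
Conditions: LiBH4, MeOH (1 equiv), THF, 0 °C
Reagents that add atoms: none
Why: Reductive cleavage of the N-acyl oxazolidinone at the exocyclic carbonyl should give the primary alcohol and return the auxiliary; at 0 °C neither retro-aldol cleavage nor epimerisation of the α-aryl centre should compete, and the acetal is inert to hydride (the descriptor at C2 changes from R to S only because the CIP priorities change).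

Step 8
Reactants: 14 (1R,2S)-1-[4-(benzyloxy)-3-methoxyphenyl]-2-[5-(1,3-dioxolan-2-yl)-2-fluoro-3-methoxyphenyl]propane-1,3-diol
Product: 15 (1R,2S)-1-[4-(benzyloxy)-3-methoxyphenyl]-3-[(tert-butyldiphenylsilyl)oxy]-2-[5-(1,3-dioxolan-2-yl)-2-fluoro-3-methoxyphenyl]propan-1-ol
Conditions: TBDPSCl, imidazole, CH2Cl2, 0 °C → rt
Reagents that add atoms: tert-butyl(chloro)diphenylsilane, CC(C)(C)[Si](Cl)(c1ccccc1)c1ccccc1
Why: Selective silylation of the primary hydroxyl, which the bulky chlorosilane should reach far faster than the secondary benzylic hydroxyl flanked by two aryl-bearing carbons.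

Step 9
Reactants: 15 (1R,2S)-1-[4-(benzyloxy)-3-methoxyphenyl]-3-[(tert-butyldiphenylsilyl)oxy]-2-[5-(1,3-dioxolan-2-yl)-2-fluoro-3-methoxyphenyl]propan-1-ol
Product: 16 3-{(1R,2S)-1-[4-(benzyloxy)-3-methoxyphenyl]-3-[(tert-butyldiphenylsilyl)oxy]-1-hydroxypropan-2-yl}-4-fluoro-5-methoxybenzaldehyde
Conditions: PPTS (cat.), acetone/H2O (10:1), 50 °C
Reagents that add atoms: water, O
Why: Mild acid-catalysed acetal hydrolysis; the buffered acidity of PPTS should suffice for the aryl dioxolane yet be too weak to ionise the p-alkoxybenzylic alcohol (which would scramble C1) or to cleave the TBDPS ether.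

Step 10
Reactants: 16 3-{(1R,2S)-1-[4-(benzyloxy)-3-methoxyphenyl]-3-[(tert-butyldiphenylsilyl)oxy]-1-hydroxypropan-2-yl}-4-fluoro-5-methoxybenzaldehyde
Product: 18 (2R,3S)-2-[4-(benzyloxy)-3-methoxyphenyl]-3-{[(tert-butyldiphenylsilyl)oxy]methyl}-7-methoxy-2,3-dihydro-1-benzofuran-5-carbaldehyde, via potassium alkoxide 17 (not isolated)
Conditions: KN(SiMe3)2 (1.0 equiv), THF (0.02 M), −78 → 0 °C
Reagents that add atoms: none
Why: KN(SiMe3)2 should convert the C2 hydroxyl of 16 into potassium alkoxide 17, which adds to C7a of ring B and expels fluoride (addition–elimination, with the developing negative charge delocalised through ring B onto the para C5 formyl oxygen); the closest known reaction type is the intramolecular SNAr etherification of 2-(2-fluoroaryl)ethanols to 2,3-dihydrobenzofurans, together with the SNAr of 4-fluorobenzaldehydes with alkoxides. The dihydrofuran ring closes in a 5-exo mode at an sp2 carbon, O1–C7a being the only new bond. No stereocentre is formed: the C2–O and C3–C3a bonds are never broken, so the (1R,2S) syn array should be carried over unchanged as the (2R,3S) trans ring. The step needs selectivity between the two oxygens, because O9 could reach C7a through an equally five-membered closure; this is secured by the TBDPS ether on O9, whose transfer to the hindered secondary benzylic oxygen is uphill and should be slow next to an activated closure at −78 to 0 °C. It also needs the formyl group to survive, which is why one equivalent of a hindered amide base is used cold and dilute: O–H deprotonation is faster than addition to the carbonyl, and hemiacetal formation between alkoxide and aldehyde is reversible.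

Step 11
Reactants: 18 (2R,3S)-2-[4-(benzyloxy)-3-methoxyphenyl]-3-{[(tert-butyldiphenylsilyl)oxy]methyl}-7-methoxy-2,3-dihydro-1-benzofuran-5-carbaldehyde
Product: 19 ethyl (E)-3-[(2R,3S)-2-[4-(benzyloxy)-3-methoxyphenyl]-3-{[(tert-butyldiphenylsilyl)oxy]methyl}-7-methoxy-2,3-dihydro-1-benzofuran-5-yl]prop-2-enoate
Conditions: Ph3P=CHCO2Et, toluene, 60 °C
Reagents that add atoms: ethyl (triphenylphosphoranylidene)acetate, CCOC(=O)C=P(c1ccccc1)(c1ccccc1)c1ccccc1
Why: Wittig olefination with a stabilised ylide, which should react only with the aldehyde and give the E-enoate under neutral conditions that expose no sensitive centre.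

Step 12
Reactants: 19 ethyl (E)-3-[(2R,3S)-2-[4-(benzyloxy)-3-methoxyphenyl]-3-{[(tert-butyldiphenylsilyl)oxy]methyl}-7-methoxy-2,3-dihydro-1-benzofuran-5-yl]prop-2-enoate
Product: 20 ethyl 3-[(2R,3S)-3-{[(tert-butyldiphenylsilyl)oxy]methyl}-2-(4-hydroxy-3-methoxyphenyl)-7-methoxy-2,3-dihydro-1-benzofuran-5-yl]propanoate
Conditions: H2 (1 atm), 10% Pd/C, EtOAc, rt
Reagents that add atoms: none
Why: Heterogeneous catalytic hydrogenation should saturate the alkene and hydrogenolyse the benzyl ether of ring A in one operation; at 1 atm in EtOAc the cyclic benzylic aryl ether (O1–C2) and the silyl ether should remain intact, as is usual for phenylcoumaran lignans.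

Step 13
Reactants: 20 ethyl 3-[(2R,3S)-3-{[(tert-butyldiphenylsilyl)oxy]methyl}-2-(4-hydroxy-3-methoxyphenyl)-7-methoxy-2,3-dihydro-1-benzofuran-5-yl]propanoate
Product: 21 3-[(2R,3S)-3-{[(tert-butyldiphenylsilyl)oxy]methyl}-2-(4-hydroxy-3-methoxyphenyl)-7-methoxy-2,3-dihydro-1-benzofuran-5-yl]propan-1-ol
Conditions: LiAlH4, THF, 0 °C; then H2O/aq. NaOH
Reagents that add atoms: none
Why: Hydride reduction of the ester to the primary alcohol; the phenoxide formed in the flask is inert and the TBDPS ether should tolerate LiAlH4 at 0 °C.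

Step 14
Reactants: 21 3-[(2R,3S)-3-{[(tert-butyldiphenylsilyl)oxy]methyl}-2-(4-hydroxy-3-methoxyphenyl)-7-methoxy-2,3-dihydro-1-benzofuran-5-yl]propan-1-ol; 22 ferulic acid ((E)-4-hydroxy-3-methoxycinnamic acid)
Product: 23 3-[(2R,3S)-3-{[(tert-butyldiphenylsilyl)oxy]methyl}-2-(4-hydroxy-3-methoxyphenyl)-7-methoxy-2,3-dihydro-1-benzofuran-5-yl]propyl (E)-3-(4-hydroxy-3-methoxyphenyl)prop-2-enoate
Conditions: 22, PPh3, DIAD, THF, 0 °C → rt
Reagents that add atoms: none
Why: Mitsunobu esterification, in which the only free alcohol is activated as an alkoxyphosphonium ion and displaced by the carboxylate of 22, the one pronucleophile acidic enough (pKa about 4.5 against about 10 for the phenols) to be deprotonated by the betaine, so the ester should form without protection of either phenol, a chemoselectivity known for phenolic acids.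

Step 15
Reactants: 23 3-[(2R,3S)-3-{[(tert-butyldiphenylsilyl)oxy]methyl}-2-(4-hydroxy-3-methoxyphenyl)-7-methoxy-2,3-dihydro-1-benzofuran-5-yl]propyl (E)-3-(4-hydroxy-3-methoxyphenyl)prop-2-enoate
Product: 24 3-[(2R,3S)-3-(hydroxymethyl)-2-(4-hydroxy-3-methoxyphenyl)-7-methoxy-2,3-dihydro-1-benzofuran-5-yl]propyl (E)-3-(4-hydroxy-3-methoxyphenyl)prop-2-enoate
Conditions: HF·pyridine, pyridine, THF, 0 °C → rt
Reagents that add atoms: none
Why: Fluoride-induced cleavage of the silyl ether, driven by Si–F bond formation; buffered HF·pyridine is not basic, so the cinnamate ester, the free phenols and the O1–C2 benzylic ether should stay intact and no stereocentre is touched.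

Compound list
1 | 4-fluoro-3-methoxybenzaldehyde | COc1cc(C=O)ccc1F | starting material
2 | 2-(4-fluoro-3-methoxyphenyl)-1,3-dioxolane | COc1cc(C2OCCO2)ccc1F | intermediate
3 | [5-(1,3-dioxolan-2-yl)-2-fluoro-3-methoxyphenyl]lithium | [Li]c1cc(C2OCCO2)cc(OC)c1F | intermediate (not isolated)
4 | 2-(4-fluoro-3-iodo-5-methoxyphenyl)-1,3-dioxolane | COc1cc(C2OCCO2)cc(I)c1F | intermediate
5 | ethyl 2-[5-(1,3-dioxolan-2-yl)-2-fluoro-3-methoxyphenyl]acetate | CCOC(=O)Cc1cc(C2OCCO2)cc(OC)c1F | intermediate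
6 | 2-[5-(1,3-dioxolan-2-yl)-2-fluoro-3-methoxyphenyl]acetic acid | OC(=O)Cc1cc(C2OCCO2)cc(OC)c1F | intermediate
7 | (R)-4-benzyl-2-oxazolidinone | O=C1N[C@H](Cc2ccccc2)CO1 | starting material
8 | 2-[5-(1,3-dioxolan-2-yl)-2-fluoro-3-methoxyphenyl]acetic pivalic anhydride | CC(C)(C)C(=O)OC(=O)Cc1cc(C2OCCO2)cc(OC)c1F | intermediate (not isolated)
9 | (R)-4-benzyl-3-{2-[5-(1,3-dioxolan-2-yl)-2-fluoro-3-methoxyphenyl]acetyl}-1,3-oxazolidin-2-one | O=C(Cc1cc(C2OCCO2)cc(OC)c1F)N1[C@H](Cc2ccccc2)COC1=O | intermediate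
10 | O-benzylvanillin (4-benzyloxy-3-methoxybenzaldehyde) | COc1cc(C=O)ccc1OCc1ccccc1 | starting material
11 | Z dibutylboron enolate of 9 | CCCCB(CCCC)O/C(=C\c1cc(C2OCCO2)cc(OC)c1F)N1[C@H](Cc2ccccc2)COC1=O | intermediate (not isolated)
12 | O-dibutylboryl aldolate of 13 | COc1cc(C2OCCO2)cc(c1F)[C@@H](C(=O)N1[C@H](Cc2ccccc2)COC1=O)[C@@H](OB(CCCC)CCCC)c1ccc(OCc2ccccc2)c(OC)c1 | intermediate (not isolated)
13 | (R)-4-benzyl-3-{(2R,3R)-3-[4-(benzyloxy)-3-methoxyphenyl]-2-[5-(1,3-dioxolan-2-yl)-2-fluoro-3-methoxyphenyl]-3-hydroxypropanoyl}-1,3-oxazolidin-2-one | COc1cc(C2OCCO2)cc(c1F)[C@@H](C(=O)N1[C@H](Cc2ccccc2)COC1=O)[C@@H](O)c1ccc(OCc2ccccc2)c(OC)c1 | intermediate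
14 | (1R,2S)-1-[4-(benzyloxy)-3-methoxyphenyl]-2-[5-(1,3-dioxolan-2-yl)-2-fluoro-3-methoxyphenyl]propane-1,3-diol | COc1cc(C2OCCO2)cc(c1F)[C@@H](CO)[C@@H](O)c1ccc(OCc2ccccc2)c(OC)c1 | intermediate
15 | (1R,2S)-1-[4-(benzyloxy)-3-methoxyphenyl]-3-[(tert-butyldiphenylsilyl)oxy]-2-[5-(1,3-dioxolan-2-yl)-2-fluoro-3-methoxyphenyl]propan-1-ol | COc1cc(C2OCCO2)cc(c1F)[C@@H](CO[Si](c1ccccc1)(c1ccccc1)C(C)(C)C)[C@@H](O)c1ccc(OCc2ccccc2)c(OC)c1 | intermediate
16 | 3-{(1R,2S)-1-[4-(benzyloxy)-3-methoxyphenyl]-3-[(tert-butyldiphenylsilyl)oxy]-1-hydroxypropan-2-yl}-4-fluoro-5-methoxybenzaldehyde | O=Cc1cc(OC)c(F)c(c1)[C@@H](CO[Si](c2ccccc2)(c2ccccc2)C(C)(C)C)[C@@H](O)c1ccc(OCc2ccccc2)c(OC)c1 | intermediate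
17 | potassium (1R,2S)-1-[4-(benzyloxy)-3-methoxyphenyl]-3-[(tert-butyldiphenylsilyl)oxy]-2-(2-fluoro-5-formyl-3-methoxyphenyl)propan-1-olate | O=Cc1cc(OC)c(F)c(c1)[C@@H](CO[Si](c2ccccc2)(c2ccccc2)C(C)(C)C)[C@@H]([O-])c1ccc(OCc2ccccc2)c(OC)c1.[K+] | intermediate (not isolated)
18 | (2R,3S)-2-[4-(benzyloxy)-3-methoxyphenyl]-3-{[(tert-butyldiphenylsilyl)oxy]methyl}-7-methoxy-2,3-dihydro-1-benzofuran-5-carbaldehyde | O=Cc2cc(OC)c3c(c2)[C@@H](CO[Si](c4ccccc4)(c4ccccc4)C(C)(C)C)[C@H](c2ccc(OCc4ccccc4)c(OC)c2)O3 | intermediate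
19 | ethyl (E)-3-[(2R,3S)-2-[4-(benzyloxy)-3-methoxyphenyl]-3-{[(tert-butyldiphenylsilyl)oxy]methyl}-7-methoxy-2,3-dihydro-1-benzofuran-5-yl]prop-2-enoate | CCOC(=O)/C=C/c2cc(OC)c3c(c2)[C@@H](CO[Si](c4ccccc4)(c4ccccc4)C(C)(C)C)[C@H](c2ccc(OCc4ccccc4)c(OC)c2)O3 | intermediate
20 | ethyl 3-[(2R,3S)-3-{[(tert-butyldiphenylsilyl)oxy]methyl}-2-(4-hydroxy-3-methoxyphenyl)-7-methoxy-2,3-dihydro-1-benzofuran-5-yl]propanoate | CCOC(=O)CCc2cc(OC)c3c(c2)[C@@H](CO[Si](c4ccccc4)(c4ccccc4)C(C)(C)C)[C@H](c2ccc(O)c(OC)c2)O3 | intermediate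
21 | 3-[(2R,3S)-3-{[(tert-butyldiphenylsilyl)oxy]methyl}-2-(4-hydroxy-3-methoxyphenyl)-7-methoxy-2,3-dihydro-1-benzofuran-5-yl]propan-1-ol | OCCCc2cc(OC)c3c(c2)[C@@H](CO[Si](c4ccccc4)(c4ccccc4)C(C)(C)C)[C@H](c2ccc(O)c(OC)c2)O3 | intermediate
22 | ferulic acid | COc1cc(/C=C/C(=O)O)ccc1O | starting material
23 | 3-[(2R,3S)-3-{[(tert-butyldiphenylsilyl)oxy]methyl}-2-(4-hydroxy-3-methoxyphenyl)-7-methoxy-2,3-dihydro-1-benzofuran-5-yl]propyl (E)-3-(4-hydroxy-3-methoxyphenyl)prop-2-enoate | COc1cc(/C=C/C(=O)OCCCc2cc(OC)c3c(c2)[C@@H](CO[Si](c4ccccc4)(c4ccccc4)C(C)(C)C)[C@H](c2ccc(O)c(OC)c2)O3)ccc1O | intermediate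
24 | 3-[(2R,3S)-3-(hydroxymethyl)-2-(4-hydroxy-3-methoxyphenyl)-7-methoxy-2,3-dihydro-1-benzofuran-5-yl]propyl (E)-3-(4-hydroxy-3-methoxyphenyl)prop-2-enoate | COc1cc(/C=C/C(=O)OCCCc2cc(OC)c3c(c2)[C@@H](CO)[C@H](c2ccc(O)c(OC)c2)O3)ccc1O | target

Total step count: 15. Longest linear sequence: 15 steps (1 to 24); 7, 10 and 22 enter as purchased materials.

Steps most likely to fail

1. Step 10 (key step). What may go wrong: migration of the silyl group from O9 to the C2 alkoxide, which frees the primary alkoxide for the competing five-membered closure at C7a, or consumption of the formyl group by hydride transfer from the alkoxide before substitution is complete. Fallback: the closure is run with an O9 ether that cannot migrate, and the silyl group is put on afterwards. Setting out from diol 14, tritylation of the primary hydroxyl (TrCl, Et3N, DMAP, CH2Cl2) should give (1R,2S)-1-[4-(benzyloxy)-3-methoxyphenyl]-2-[5-(1,3-dioxolan-2-yl)-2-fluoro-3-methoxyphenyl]-3-(trityloxy)propan-1-ol F1. PPTS in wet acetone should then free the aldehyde to give 3-{(1R,2S)-1-[4-(benzyloxy)-3-methoxyphenyl]-1-hydroxy-3-(trityloxy)propan-2-yl}-4-fluoro-5-methoxybenzaldehyde F2. KN(SiMe3)2 in THF at −78 to 0 °C should close the ring to (2R,3S)-2-[4-(benzyloxy)-3-methoxyphenyl]-7-methoxy-3-[(trityloxy)methyl]-2,3-dihydro-1-benzofuran-5-carbaldehyde F3. Aqueous AcOH (80%, 40 °C) should remove the trityl group to give (2R,3S)-2-[4-(benzyloxy)-3-methoxyphenyl]-3-(hydroxymethyl)-7-methoxy-2,3-dihydro-1-benzofuran-5-carbaldehyde F4, and TBDPSCl with imidazole should bring the route back at 18.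

2. Step 2. What may go wrong: deprotonation between the methoxy and acetal groups instead of next to fluorine, or attack of the base on the acetal C–H with fragmentation of the dioxolane. Fallback: sterically controlled C–H borylation in place of lithiation. Setting out from 2, [Ir(OMe)(cod)]2 with dtbpy and B2pin2 (THF, 80 °C) should borylate the only ring C–H whose sole neighbour is fluorine, giving 2-[4-fluoro-3-methoxy-5-(4,4,5,5-tetramethyl-1,3,2-dioxaborolan-2-yl)phenyl]-1,3-dioxolane F5. Copper-mediated iododeboronation (CuI, 1,10-phenanthroline, KI, air, MeOH/H2O, 80 °C) should then give iodide 4, where the route resumes.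

3. Step 14. What may go wrong: alkylation of a phenol oxygen (ring A of 21 or the phenol of 22) by the alkoxyphosphonium ion in competition with the carboxylate, or anhydride formation from the acid, giving mixtures that are hard to separate from the hydrazine by-product. Fallback: the activation is reversed, so that a carboxylate is alkylated under conditions in which phenols stay protonated. Setting out from 21, Appel bromination (CBr4, PPh3, CH2Cl2, 0 °C) should give 4-[(2R,3S)-5-(3-bromopropyl)-3-{[(tert-butyldiphenylsilyl)oxy]methyl}-7-methoxy-2,3-dihydro-1-benzofuran-2-yl]-2-methoxyphenol F6. Treatment with ferulic acid 22 and KHCO3 in DMF at 40 °C should alkylate only the carboxylate and give 23, where the route resumes.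

Further compounds
F1 | step 10 | (1R,2S)-1-[4-(benzyloxy)-3-methoxyphenyl]-2-[5-(1,3-dioxolan-2-yl)-2-fluoro-3-methoxyphenyl]-3-(trityloxy)propan-1-ol | COc1cc(C2OCCO2)cc(c1F)[C@@H](COC(c1ccccc1)(c1ccccc1)c1ccccc1)[C@@H](O)c1ccc(OCc2ccccc2)c(OC)c1
F2 | step 10 | 3-{(1R,2S)-1-[4-(benzyloxy)-3-methoxyphenyl]-1-hydroxy-3-(trityloxy)propan-2-yl}-4-fluoro-5-methoxybenzaldehyde | O=Cc1cc(OC)c(F)c(c1)[C@@H](COC(c2ccccc2)(c2ccccc2)c2ccccc2)[C@@H](O)c1ccc(OCc2ccccc2)c(OC)c1
F3 | step 10 | (2R,3S)-2-[4-(benzyloxy)-3-methoxyphenyl]-7-methoxy-3-[(trityloxy)methyl]-2,3-dihydro-1-benzofuran-5-carbaldehyde | O=Cc2cc(OC)c3c(c2)[C@@H](COC(c4ccccc4)(c4ccccc4)c4ccccc4)[C@H](c2ccc(OCc4ccccc4)c(OC)c2)O3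
F4 | step 10 | (2R,3S)-2-[4-(benzyloxy)-3-methoxyphenyl]-3-(hydroxymethyl)-7-methoxy-2,3-dihydro-1-benzofuran-5-carbaldehyde | O=Cc2cc(OC)c3c(c2)[C@@H](CO)[C@H](c2ccc(OCc4ccccc4)c(OC)c2)O3
F5 | step 2 | 2-[4-fluoro-3-methoxy-5-(4,4,5,5-tetramethyl-1,3,2-dioxaborolan-2-yl)phenyl]-1,3-dioxolane | COc1cc(C2OCCO2)cc(B3OC(C)(C)C(C)(C)O3)c1F
F6 | step 14 | 4-[(2R,3S)-5-(3-bromopropyl)-3-{[(tert-butyldiphenylsilyl)oxy]methyl}-7-methoxy-2,3-dihydro-1-benzofuran-2-yl]-2-methoxyphenol | BrCCCc2cc(OC)c3c(c2)[C@@H](CO[Si](c4ccccc4)(c4ccccc4)C(C)(C)C)[C@H](c2ccc(O)c(OC)c2)O3
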